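**Retrosynthetic overview**
1. Endgame: the target comes from ester 23 by fluoride/hydroxide deprotection; its enoate is made by Horner–Wadsworth–Emmons reaction at C13, the 8(17)-methylene by Wittig reaction of the C8 ketone 20, and the C10 methyl by cuprate addition to the Δ9(10)-8-one 18.
2. Key disconnection: both carbocycles of 18 come from the cyclobutanone–alkyne 17. The tethered C9≡C10 bond is inserted into the C5–C8 bond of the four-membered ring C5–C6–C7–C8 (two-atom ring expansion to ring B), and the same event closes ring A through the new C5–C10 bond.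
3. Enabling feature: C8, the ring-B carbon that carries the exocyclic methylene, is a latent ketone. The ring-B path C5–C6–C7–C8(=O) is therefore a strained four-carbon acyl unit, and its neighbours C9–C10 are a two-carbon π unit already tied to C5 by the ring-A chain C1–C4.
4. Precursor 17: cyclobutanone from ethylene and the keteniminium of amide 10; C4 quaternary centre by anti alkylation of γ-lactone 8; C2 bought as (S)-epichlorohydrin; side chain from hex-5-yn-2-one.
5. Ring order: temporary γ-lactone, then cyclobutane, then rings A and B together in step 8; C4, C5, C10 and C9 are relayed from C2 by substrate control.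

Key step: step 8

Remark: the SMILES is read as a cis-fused decalin, (2S,4R,5S,9S,10R,13E) in labdane locants (ring A = C1–C5, C10; ring B = C5–C10; C17 = CH2 on C8; C18 = carboxyl on C4; C20 = methyl on C10), with H-5, CH3-10, the C4 methyl, the C2 hydroxyl and the C9 side chain on one face and the C4 carboxyl on the other; these locants are used throughout.

**Step 1**
Reactants: 1 hex-5-yn-2-one
Product: 2 2-(but-3-yn-1-yl)-2-methyl-1,3-dioxolane
Conditions: HOCH2CH2OH, p-TsOH (cat.), benzene, reflux (Dean–Stark)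
Reagents that add atoms: ethylene glycol, OCCO
Why: Acid-catalysed ketalisation with azeotropic removal of water should mask the future C13 ketone as a dioxolane that tolerates the organolithium, triflic anhydride, rhodium and cuprate steps; no stereocentre is involved.

**Step 2**
Reactants: 2 2-(but-3-yn-1-yl)-2-methyl-1,3-dioxolane; 3 (S)-epichlorohydrin
Product: 5 2-methyl-2-{5-[(2S)-oxiran-2-yl]pent-3-yn-1-yl}-1,3-dioxolane, via chlorohydrin 4 (not isolated)
Conditions: n-BuLi, THF, −78 °C; BF3·OEt2, then 3, −78 °C; then NaOH, MeOH/H2O, 0 °C → rt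
Reagents that add atoms: none
Why: The lithium acetylide of 2, activated by BF3·OEt2 (Yamaguchi–Hirao alkynylation), should open the epoxide of 3 at its CH2 terminus, and NaOH then closes the chlorohydrin to the new terminal epoxide (intramolecular Williamson etherification); no bond to the stereocentre (C2) is broken, so its configuration is the one bought with 3.

**Step 3**
Reactants: 5 2-methyl-2-{5-[(2S)-oxiran-2-yl]pent-3-yn-1-yl}-1,3-dioxolane; 6 propanoic acid
Product: 8 (5R)-3-methyl-5-[5-(2-methyl-1,3-dioxolan-2-yl)pent-2-yn-1-yl]oxolan-2-one (both C3 epimers), via hydroxy acid 7 (not isolated)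
Conditions: 6, LDA (2 equiv), THF, 0 °C; then 5, rt; 1 M HCl to pH 3, 0 °C; PPTS (cat.), CH2Cl2, rt
Reagents that add atoms: none
Why: The dianion of propanoic acid should open the epoxide at its unsubstituted carbon C3 (SN2 alkylation of a carboxylic acid dianion) and the γ-hydroxy acid lactonises on mild acidification; C2 is untouched and the configuration at C4, formed as both epimers, is erased in step 4.

**Step 4**
Reactants: 8 lactone (both C3 epimers); 9 2-bromo-N,N-dimethylacetamide
Product: 10 2-{(3R,5S)-3-methyl-5-[5-(2-methyl-1,3-dioxolan-2-yl)pent-2-yn-1-yl]-2-oxooxolan-3-yl}-N,N-dimethylacetamide (methyl cis and acetamide arm trans to the 5-substituent)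
Conditions: LDA, THF, −78 °C; 9, DMPU, −78 → −30 °C
Reagents that add atoms: none
Why: Alkylation of the lactone enolate with the α-bromo amide should occur on the enolate face anti to the C5 substituent of the five-membered ring (1,3-induction known for γ-substituted butyrolactone enolates), which sets the C4 quaternary centre with the methyl cis and the acetamide arm trans to the propargylic chain.

**Step 5**
Reactants: 10 lactone amide; 11 ethylene
Product: 13 (3R,5S)-3-methyl-5-[5-(2-methyl-1,3-dioxolan-2-yl)pent-2-yn-1-yl]-3-(2-oxocyclobutyl)oxolan-2-one (both epimers at the cyclobutanone α-carbon C5), via cyclobutaniminium triflate 12 (not isolated)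
Conditions: Tf2O, 2,4,6-collidine, ethylene (5 bar), ClCH2CH2Cl, 60 °C; then aq. NaHCO3, rt
Reagents that add atoms: water, O
Why: Tf2O/collidine should turn the tertiary amide selectively into its keteniminium triflate, which adds thermally to ethylene in a [2+2] cycloaddition (Ghosez keteniminium–olefin reaction) and is hydrolysed to the cyclobutanone; the alkyne, held trans across the lactone ring, cannot reach the keteniminium, and the new α-stereocentre C5 is expected as a mixture that step 8 is designed to accept.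

**Step 6**
Reactants: 13 cyclobutanone lactone
Product: 16 (2R,4S)-4-[(tert-butyldimethylsilyl)oxy]-2-methyl-9-(2-methyl-1,3-dioxolan-2-yl)-2-(2-oxocyclobutyl)non-6-ynoic acid, via lithium hydroxy carboxylate 14 (not isolated), via bis-silyl compound 15 (not isolated)
Conditions: LiOH, THF/H2O, 0 °C → rt, evaporate; TBSCl, imidazole, DMF, rt; K2CO3, MeOH/H2O, rt; aq. KHSO4 to pH 4
Reagents that add atoms: lithium hydroxide, [Li+].[OH-]; tert-butyldimethylsilyl chloride, CC(C)(C)[Si](C)(C)Cl
Why: Saponification should open the lactone, silylation of the dry lithium salt caps the C2 hydroxyl (and the carboxylate) before relactonisation is possible, and only the labile silyl ester is cleaved by aqueous carbonate; C2 and C4 are not touched and C5 remains an epimerisable mixture.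

**Step 7**
Reactants: 16 silyloxy acid
Product: 17 2-(trimethylsilyl)ethyl (2R,4S)-4-[(tert-butyldimethylsilyl)oxy]-2-methyl-9-(2-methyl-1,3-dioxolan-2-yl)-2-(2-oxocyclobutyl)non-6-ynoate
Conditions: Me3SiCH2CH2OH, PPh3, DIAD, THF, 0 °C → rt
Reagents that add atoms: 2-(trimethylsilyl)ethanol, C[Si](C)(C)CCO
Why: In the Mitsunobu esterification the hindered carboxylate is the nucleophile and the reaction takes place at the primary carbon of the activated alcohol, so the quaternary C4 does not slow it; the 2-(trimethylsilyl)ethyl ester is chosen because fluoride later removes it without attack at the hindered carbonyl.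

**Step 8**
Reactants: 17 cyclobutanone–alkyne
Product: 18 2-(trimethylsilyl)ethyl (1R,3S,8aS)-3-[(tert-butyldimethylsilyl)oxy]-1-methyl-5-[2-(2-methyl-1,3-dioxolan-2-yl)ethyl]-6-oxo-1,2,3,4,6,7,8,8a-octahydronaphthalene-1-carboxylate (the Δ9(10)-8-one; H-5, the C4 methyl and the C2 silyloxy group on one face)
Conditions: [Rh(C2H4)2Cl]2 (5 mol %), P[3,5-(CF3)2C6H3]3 (20 mol %), 2-amino-3-picoline (20 mol %), 1,4-dioxane, 130 °C
Reagents that add atoms: none
Why: Monovalent rhodium, directed by the ketimine that the cyclobutanone forms reversibly with 2-amino-3-picoline, should add oxidatively into the strained C5–C8 bond to give a five-membered acyl–alkyl rhodacycle of trivalent rhodium, the tethered C9≡C10 bond then inserts (C10 to C5, C9 to Rh) and reductive elimination joins C9 to the acyl carbon C8. The closest known reaction type is the rhodium-catalysed intramolecular "cut-and-sew" [4+2] coupling of cyclobutanones that carry an alkyne tether at C2, which gives cyclohexenone-fused bicycles. Ring A (C1–C5, C10) closes by 6-exo-dig carbometalation of the alkyne that makes the C5–C10 bond, and ring B arises from the four-membered ring C5–C6–C7–C8 by two-atom expansion when C10 and C9 are stitched into its cleaved C5–C8 bond, the release of cyclobutanone strain being the driving force. No stereocentre is created, but C5 is fixed here: its epimers interconvert through the enamine tautomer of the ketimine, and ring closure should run through the chair-like array with C6, the C2 silyl ether and the C4 methyl equatorial and the C4 ester axial, which places H-5 on the face of the C4 methyl and the C2 oxygen as in the target. The step needs cleavage of the more substituted C5–C8 bond and not of C7–C8, and the tether secures it because only rhodium bound to C5 can reach the alkyne while insertion into C7–C8 is reversible and unproductive. Alkyne cyclotrimerisation and decarbonylation should be held back by the bulky, electron-poor phosphine.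

**Step 9**
Reactants: 18 bicyclic enone
Product: 20 2-(trimethylsilyl)ethyl (1R,3S,4aS,5R,8aS)-3-[(tert-butyldimethylsilyl)oxy]-1,4a-dimethyl-5-[2-(2-methyl-1,3-dioxolan-2-yl)ethyl]-6-oxodecahydronaphthalene-1-carboxylate (cis-fused; side chain cis to the C10 methyl), via silyl enol ether 19 (not isolated)
Conditions: Me2CuLi (from MeLi and CuI), TMSCl, THF, −78 → −20 °C; then K2CO3, MeOH, rt
Reagents that add atoms: methyllithium, [Li]C (delivered as Me2CuLi); chlorotrimethylsilane, C[Si](C)(C)Cl (kept only in intermediate 19)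
Why: TMSCl-accelerated conjugate addition of the Gilman reagent should deliver the methyl group to C10 on the face of H-5 (the cis-decalin outcome usual for octalones, reinforced here because the opposite face is screened by the axial C4 ester), and carbonate in methanol then cleaves the silyl enol ether and equilibrates the epimerisable C9 to the isomer with the side chain equatorial on ring B and cis to the C10 methyl, the other epimer being 1,3-diaxial to C4.

**Step 10**
Reactants: 20 decalone
Product: 21 2-(trimethylsilyl)ethyl (1R,3S,4aR,5S,8aS)-3-[(tert-butyldimethylsilyl)oxy]-1,4a-dimethyl-6-methylidene-5-[2-(2-methyl-1,3-dioxolan-2-yl)ethyl]decahydronaphthalene-1-carboxylate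
Conditions: Ph3PCH3Br, KOtBu, toluene, 80 °C
Reagents that add atoms: methyltriphenylphosphonium bromide, C[P+](c1ccccc1)(c1ccccc1)c1ccccc1.[Br-]
Why: Wittig methylenation with the ylide at elevated temperature is the standard way to convert hindered 8-oxo decalins into their exocyclic methylene compounds; C9 already has its thermodynamic configuration, so the basic medium cannot erode it.

**Step 11**
Reactants: 21 methylene ketal
Product: 22 2-(trimethylsilyl)ethyl (1R,3S,4aR,5S,8aS)-3-[(tert-butyldimethylsilyl)oxy]-1,4a-dimethyl-6-methylidene-5-(3-oxobutyl)decahydronaphthalene-1-carboxylate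
Conditions: PPTS, acetone/H2O, 50 °C
Reagents that add atoms: water, O
Why: Acid-catalysed transketalisation to acetone should free the methyl ketone under conditions that leave the secondary TBS ether, the silylethyl ester and the 1,1-disubstituted alkene untouched.

**Step 12**
Reactants: 22 methyl ketone
Product: 23 2-(trimethylsilyl)ethyl (1R,3S,4aR,5S,8aS)-3-[(tert-butyldimethylsilyl)oxy]-5-[(3E)-5-methoxy-3-methyl-5-oxopent-3-en-1-yl]-1,4a-dimethyl-6-methylidenedecahydronaphthalene-1-carboxylate
Conditions: (MeO)2P(O)CH2CO2Me, NaH, THF, 0 °C → reflux; chromatographic removal of the Z isomer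
Reagents that add atoms: trimethyl phosphonoacetate, COC(=O)CP(=O)(OC)OC
Why: Horner–Wadsworth–Emmons olefination of the methyl ketone should give mainly the E trisubstituted enoate (ester anti to the larger alkyl branch), the minor Z isomer being removed by chromatography.

**Step 13**
Reactants: 23 protected diester
Product: 25 (1R,3S,4aR,5S,8aS)-5-[(3E)-4-carboxy-3-methylbut-3-en-1-yl]-3-hydroxy-1,4a-dimethyl-6-methylidenedecahydronaphthalene-1-carboxylic acid (target), via hydroxy acid methyl ester 24 (not isolated)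
Conditions: TBAF, THF, rt → 40 °C; then LiOH, MeOH/H2O, 40 °C; 1 M HCl to pH 3, 0 °C
Reagents that add atoms: lithium hydroxide, [Li+].[OH-]
Why: Fluoride should cleave the TBS ether and fragment the 2-(trimethylsilyl)ethyl ester (to ethylene and Me3SiF) without attack at the hindered C4 carbonyl, and LiOH then saponifies the unhindered conjugated methyl ester; because the C2 hydroxyl and the C4 carboxyl are trans on ring A the product cannot lactonise, and neither alkene is expected to migrate under these mild conditions.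

**Compound list**
1 | hex-5-yn-2-one | CC(=O)CCC#C | starting material
2 | 2-(but-3-yn-1-yl)-2-methyl-1,3-dioxolane | CC1(CCC#C)OCCO1 | intermediate
3 | (S)-epichlorohydrin, (2S)-2-(chloromethyl)oxirane | ClC[C@@H]1CO1 | starting material
4 | (2S)-1-chloro-7-(2-methyl-1,3-dioxolan-2-yl)hept-4-yn-2-ol | ClC[C@@H](O)CC#CCCC1(C)OCCO1 | intermediate
5 | 2-methyl-2-{5-[(2S)-oxiran-2-yl]pent-3-yn-1-yl}-1,3-dioxolane | CC1(CCC#CC[C@H]2CO2)OCCO1 | intermediate
6 | propanoic acid | CCC(=O)O | starting material
7 | (4R)-4-hydroxy-2-methyl-9-(2-methyl-1,3-dioxolan-2-yl)non-6-ynoic acid (both C2 epimers) | CC(C[C@@H](O)CC#CCCC1(C)OCCO1)C(=O)O | intermediate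
8 | (5R)-3-methyl-5-[5-(2-methyl-1,3-dioxolan-2-yl)pent-2-yn-1-yl]oxolan-2-one (both C3 epimers) | CC1C[C@H](CC#CCCC2(C)OCCO2)OC1=O | intermediate
9 | 2-bromo-N,N-dimethylacetamide | CN(C)C(=O)CBr | starting material
10 | 2-{(3R,5S)-3-methyl-5-[5-(2-methyl-1,3-dioxolan-2-yl)pent-2-yn-1-yl]-2-oxooxolan-3-yl}-N,N-dimethylacetamide | CN(C)C(=O)C[C@@]1(C)C[C@H](CC#CCCC2(C)OCCO2)OC1=O | intermediate
11 | ethylene | C=C | starting material
12 | N,N-dimethyl-2-{(3R,5S)-3-methyl-5-[5-(2-methyl-1,3-dioxolan-2-yl)pent-2-yn-1-yl]-2-oxooxolan-3-yl}cyclobutan-1-iminium triflate (both epimers at the ring CH) | C[N+](C)=C1CCC1[C@@]3(C)C[C@H](CC#CCCC2(C)OCCO2)OC3=O.[O-]S(=O)(=O)C(F)(F)F | intermediate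
13 | (3R,5S)-3-methyl-5-[5-(2-methyl-1,3-dioxolan-2-yl)pent-2-yn-1-yl]-3-(2-oxocyclobutyl)oxolan-2-one (both epimers at C5, the cyclobutanone α-carbon) | O=C1CCC1[C@@]3(C)C[C@H](CC#CCCC2(C)OCCO2)OC3=O | intermediate
14 | lithium (2R,4S)-4-hydroxy-2-methyl-9-(2-methyl-1,3-dioxolan-2-yl)-2-(2-oxocyclobutyl)non-6-ynoate | [Li+].[O-]C(=O)[C@](C)(C[C@@H](O)CC#CCCC1(C)OCCO1)C2CCC2=O | intermediate
15 | tert-butyldimethylsilyl (2R,4S)-4-[(tert-butyldimethylsilyl)oxy]-2-methyl-9-(2-methyl-1,3-dioxolan-2-yl)-2-(2-oxocyclobutyl)non-6-ynoate | CC(C)(C)[Si](C)(C)OC(=O)[C@](C)(C[C@@H](O[Si](C)(C)C(C)(C)C)CC#CCCC1(C)OCCO1)C2CCC2=O | intermediate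
16 | (2R,4S)-4-[(tert-butyldimethylsilyl)oxy]-2-methyl-9-(2-methyl-1,3-dioxolan-2-yl)-2-(2-oxocyclobutyl)non-6-ynoic acid | OC(=O)[C@](C)(C[C@@H](O[Si](C)(C)C(C)(C)C)CC#CCCC1(C)OCCO1)C2CCC2=O | intermediate
17 | 2-(trimethylsilyl)ethyl (2R,4S)-4-[(tert-butyldimethylsilyl)oxy]-2-methyl-9-(2-methyl-1,3-dioxolan-2-yl)-2-(2-oxocyclobutyl)non-6-ynoate | C[Si](C)(C)CCOC(=O)[C@](C)(C[C@@H](O[Si](C)(C)C(C)(C)C)CC#CCCC1(C)OCCO1)C2CCC2=O | intermediate
18 | 2-(trimethylsilyl)ethyl (1R,3S,8aS)-3-[(tert-butyldimethylsilyl)oxy]-1-methyl-5-[2-(2-methyl-1,3-dioxolan-2-yl)ethyl]-6-oxo-1,2,3,4,6,7,8,8a-octahydronaphthalene-1-carboxylate | O=C1CC[C@H]2C(=C1CCC3(C)OCCO3)C[C@H](O[Si](C)(C)C(C)(C)C)C[C@@]2(C)C(=O)OCC[Si](C)(C)C | intermediate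
19 | 2-(trimethylsilyl)ethyl (1R,3S,4aS,8aS)-3-[(tert-butyldimethylsilyl)oxy]-1,4a-dimethyl-5-[2-(2-methyl-1,3-dioxolan-2-yl)ethyl]-6-[(trimethylsilyl)oxy]-1,2,3,4,4a,7,8,8a-octahydronaphthalene-1-carboxylate | C[Si](C)(C)OC1=C(CCC3(C)OCCO3)[C@@]2(C)C[C@H](O[Si](C)(C)C(C)(C)C)C[C@@](C)(C(=O)OCC[Si](C)(C)C)[C@H]2CC1 | intermediate
20 | 2-(trimethylsilyl)ethyl (1R,3S,4aS,5R,8aS)-3-[(tert-butyldimethylsilyl)oxy]-1,4a-dimethyl-5-[2-(2-methyl-1,3-dioxolan-2-yl)ethyl]-6-oxodecahydronaphthalene-1-carboxylate | O=C1CC[C@H]2[C@](C)(C[C@H](O[Si](C)(C)C(C)(C)C)C[C@@]2(C)C(=O)OCC[Si](C)(C)C)[C@H]1CCC3(C)OCCO3 | intermediate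
21 | 2-(trimethylsilyl)ethyl (1R,3S,4aR,5S,8aS)-3-[(tert-butyldimethylsilyl)oxy]-1,4a-dimethyl-6-methylidene-5-[2-(2-methyl-1,3-dioxolan-2-yl)ethyl]decahydronaphthalene-1-carboxylate | C=C1CC[C@H]2[C@](C)(C[C@H](O[Si](C)(C)C(C)(C)C)C[C@@]2(C)C(=O)OCC[Si](C)(C)C)[C@H]1CCC3(C)OCCO3 | intermediate
22 | 2-(trimethylsilyl)ethyl (1R,3S,4aR,5S,8aS)-3-[(tert-butyldimethylsilyl)oxy]-1,4a-dimethyl-6-methylidene-5-(3-oxobutyl)decahydronaphthalene-1-carboxylate | C=C1CC[C@H]2[C@](C)(C[C@H](O[Si](C)(C)C(C)(C)C)C[C@@]2(C)C(=O)OCC[Si](C)(C)C)[C@H]1CCC(C)=O | intermediate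
23 | 2-(trimethylsilyl)ethyl (1R,3S,4aR,5S,8aS)-3-[(tert-butyldimethylsilyl)oxy]-5-[(3E)-5-methoxy-3-methyl-5-oxopent-3-en-1-yl]-1,4a-dimethyl-6-methylidenedecahydronaphthalene-1-carboxylate | C=C1CC[C@H]2[C@](C)(C[C@H](O[Si](C)(C)C(C)(C)C)C[C@@]2(C)C(=O)OCC[Si](C)(C)C)[C@H]1CC/C(C)=C/C(=O)OC | intermediate
24 | (1R,3S,4aR,5S,8aS)-3-hydroxy-5-[(3E)-5-methoxy-3-methyl-5-oxopent-3-en-1-yl]-1,4a-dimethyl-6-methylidenedecahydronaphthalene-1-carboxylic acid | C=C1CC[C@H]2[C@](C)(C[C@H](O)C[C@@]2(C)C(=O)O)[C@H]1CC/C(C)=C/C(=O)OC | intermediate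
25 | (1R,3S,4aR,5S,8aS)-5-[(3E)-4-carboxy-3-methylbut-3-en-1-yl]-3-hydroxy-1,4a-dimethyl-6-methylidenedecahydronaphthalene-1-carboxylic acid | C=C1CC[C@H]2[C@](C)(C[C@H](O)C[C@@]2(C)C(=O)O)[C@H]1CC/C(C)=C/C(=O)O | target

**Step count**
Total steps: 13. Longest linear sequence: 13 steps (from hex-5-yn-2-one 1).

**Steps most likely to fail**

Step 8. What may go wrong: slow oxidative addition into the neopentyl-type C5–C8 bond next to the quaternary C4, decarbonylation of the rhodacycle, alkyne oligomerisation, or incomplete equilibration of the C5 epimers so that part of the material closes into the wrong ring-fusion series. The fallback separates ring-A closure from ring-B formation: a Pauson–Khand reaction builds ring A with a five-membered ring, which is then enlarged by one carbon. It sets out from lactone 8. Aldol addition of its lithium enolate to acetaldehyde (anti to the C5 chain) should give the 3-(1-hydroxyethyl) lactone F1, and dehydration with the Burgess reagent the 3-vinyl lactone F2. The sequence of steps 6 and 7 (LiOH; TBSCl, imidazole; K2CO3, MeOH/H2O; then Me3SiCH2CH2OH, PPh3, DIAD) would pass through the lithium hydroxy carboxylate F3 and the bis-silyl compound F4 to the silyloxy acid F5 and the enyne ester F6. Co2(CO)8 followed by N-methylmorpholine N-oxide should then close ring A and a cyclopentenone whose carbonyl C8 lies between C9 and C6, giving the bicyclic cyclopentenone F7. Me2CuLi in Et2O, followed by NH4Cl and K2CO3/MeOH equilibration, should give the cis-fused hydrindanone F8. Diazomethane with catalytic BF3·OEt2 should finally insert C7 between C8 and the less substituted C6, and the fallback comes back to the route at decalone 20.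

Step 9. What may go wrong: no reaction or 1,2-addition of the cuprate at the fully substituted, sterically screened enone. The fallback brings in the angular methyl as a cyclopropane methylene and sets out from enone 18. Luche reduction (NaBH4, CeCl3·7H2O, MeOH; axial hydride delivery) should give the 8β-allylic alcohol F9. Hydroxyl-directed Simmons–Smith cyclopropanation (Et2Zn, CH2I2) delivers CH2 to the C9=C10 bond syn to the hydroxyl, giving the cyclopropyl carbinol F10. Dess–Martin oxidation gives the cyclopropyl ketone F11. Li in NH3/THF at −78 °C should cleave the cyclopropane bond between C9 and the new CH2, the bond that overlaps with the carbonyl π system, which unveils the C10 methyl cis to H-5. Protonation and K2CO3/MeOH equilibration at C9 bring the fallback back to the route at decalone 20.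

Step 5. What may go wrong: over-activation by Tf2O (opening of the dioxolane or of the lactone) or oligomerisation of the hindered keteniminium before ethylene captures it. The fallback builds the cyclobutanone by ring expansion of an oxaspiropentane and sets out from lactone 8. Hydroxymethylation of its lithium enolate with gaseous formaldehyde (anti to the C5 chain) should give the hydroxymethyl lactone F12, and Dess–Martin oxidation the aldehyde F13. Wittig reaction with cyclopropylidenetriphenylphosphorane (from cyclopropyltriphenylphosphonium bromide and NaH) gives the alkylidenecyclopropane F14. Epoxidation with mCPBA (buffered with NaHCO3) gives the oxaspiropentane F15, and LiI in CH2Cl2 should induce its rearrangement to the cyclobutanone, coming back to the route at compound 13.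

**Further compounds**
F1 | step 8 | (5S)-3-(1-hydroxyethyl)-3-methyl-5-[5-(2-methyl-1,3-dioxolan-2-yl)pent-2-yn-1-yl]oxolan-2-one (hydroxyethyl trans to the 5-substituent, carbinol epimers) | CC(O)[C@@]1(C)C[C@H](CC#CCCC2(C)OCCO2)OC1=O
F2 | step 8 | (5S)-3-ethenyl-3-methyl-5-[5-(2-methyl-1,3-dioxolan-2-yl)pent-2-yn-1-yl]oxolan-2-one (vinyl trans to the 5-substituent) | C=C[C@@]1(C)C[C@H](CC#CCCC2(C)OCCO2)OC1=O
F3 | step 8 | lithium 2-ethenyl-4-hydroxy-2-methyl-9-(2-methyl-1,3-dioxolan-2-yl)non-6-ynoate | [Li+].[O-]C(=O)[C@@](C)(C=C)C[C@@H](O)CC#CCCC1(C)OCCO1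
F4 | step 8 | tert-butyldimethylsilyl 4-[(tert-butyldimethylsilyl)oxy]-2-ethenyl-2-methyl-9-(2-methyl-1,3-dioxolan-2-yl)non-6-ynoate | CC(C)(C)[Si](C)(C)OC(=O)[C@@](C)(C=C)C[C@@H](O[Si](C)(C)C(C)(C)C)CC#CCCC1(C)OCCO1
F5 | step 8 | 4-[(tert-butyldimethylsilyl)oxy]-2-ethenyl-2-methyl-9-(2-methyl-1,3-dioxolan-2-yl)non-6-ynoic acid | OC(=O)[C@@](C)(C=C)C[C@@H](O[Si](C)(C)C(C)(C)C)CC#CCCC1(C)OCCO1
F6 | step 8 | 2-(trimethylsilyl)ethyl 4-[(tert-butyldimethylsilyl)oxy]-2-ethenyl-2-methyl-9-(2-methyl-1,3-dioxolan-2-yl)non-6-ynoate | C[Si](C)(C)CCOC(=O)[C@@](C)(C=C)C[C@@H](O[Si](C)(C)C(C)(C)C)CC#CCCC1(C)OCCO1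
F7 | step 8 | bicyclic cyclopentenone, ring A fused to a cyclopent-2-enone with C8=O between C9 and C6 (H-5 on the face of the C4 methyl and the C2 silyloxy group) | O=C1C[C@H]2C(=C1CCC3(C)OCCO3)C[C@H](O[Si](C)(C)C(C)(C)C)C[C@@]2(C)C(=O)OCC[Si](C)(C)C
F8 | step 8 | cis-fused hydrindanone with the C10 methyl cis to H-5 and the side chain cis to that methyl | O=C1C[C@H]2[C@](C)(C[C@H](O[Si](C)(C)C(C)(C)C)C[C@@]2(C)C(=O)OCC[Si](C)(C)C)[C@H]1CCC3(C)OCCO3
F9 | step 9 | 8β-hydroxy Δ9(10)-octalin (allylic alcohol from 18) | O[C@H]1CC[C@H]2C(=C1CCC3(C)OCCO3)C[C@H](O[Si](C)(C)C(C)(C)C)C[C@@]2(C)C(=O)OCC[Si](C)(C)C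
F10 | step 9 | 9,10-methano-8β-ol (cyclopropyl carbinol, CH2 on the face of H-5) | O[C@H]1CC[C@H]2[C@]3(C[C@@]13CCC4(C)OCCO4)C[C@H](O[Si](C)(C)C(C)(C)C)C[C@@]2(C)C(=O)OCC[Si](C)(C)C
F11 | step 9 | 9,10-methano-8-one (cyclopropyl ketone) | O=C1CC[C@H]2[C@]3(C[C@@]13CCC4(C)OCCO4)C[C@H](O[Si](C)(C)C(C)(C)C)C[C@@]2(C)C(=O)OCC[Si](C)(C)C
F12 | step 5 | (5S)-3-(hydroxymethyl)-3-methyl-5-[5-(2-methyl-1,3-dioxolan-2-yl)pent-2-yn-1-yl]oxolan-2-one (hydroxymethyl trans to the 5-substituent) | OC[C@@]1(C)C[C@H](CC#CCCC2(C)OCCO2)OC1=O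
F13 | step 5 | 3-methyl-5-[5-(2-methyl-1,3-dioxolan-2-yl)pent-2-yn-1-yl]-2-oxooxolane-3-carbaldehyde (formyl trans to the 5-substituent) | O=C[C@@]1(C)C[C@H](CC#CCCC2(C)OCCO2)OC1=O
F14 | step 5 | 3-(cyclopropylidenemethyl)-3-methyl-5-[5-(2-methyl-1,3-dioxolan-2-yl)pent-2-yn-1-yl]oxolan-2-one | C(=C1CC1)[C@@]2(C)C[C@H](CC#CCCC3(C)OCCO3)OC2=O
F15 | step 5 | 3-methyl-3-(1-oxaspiro[2.2]pentan-2-yl)-5-[5-(2-methyl-1,3-dioxolan-2-yl)pent-2-yn-1-yl]oxolan-2-one (epoxide epimers) | C1CC12OC2[C@@]3(C)C[C@H](CC#CCCC4(C)OCCO4)OC3=O
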